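(All constants belong to no real substance; the run is a simulation.)

Slowness came first: the solid reagent feeds coupling partner with a time constant of 8.33 h, and Friday's and Monday's flasks have the same charges and differ in temperature.

    free catalyst + left-handed substrate ⇌ catalyst intermediate A (K1 = 21 M⁻¹, k1 = 21000 M⁻¹ h⁻¹, Ea1 = 38.0 kJ mol⁻¹, ΔH1 = −83.0 kJ mol⁻¹)
    free catalyst + right-handed substrate ⇌ catalyst intermediate B (K2 = 25 M⁻¹, k2 = 14000 M⁻¹ h⁻¹, Ea2 = 47.0 kJ mol⁻¹, ΔH2 = 41.0 kJ mol⁻¹)
    coupling partner + catalyst intermediate A → free catalyst + left-handed product (k3 = 1200 M⁻¹ h⁻¹, Ea3 = 57.0 kJ mol⁻¹)
    coupling partner + catalyst intermediate B → free catalyst + right-handed product (k4 = 59 M⁻¹ h⁻¹, Ea4 = 52.0 kJ mol⁻¹)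
    solid reagent ⇌ coupling partner, rate k5*(cs5 - [coupling partner]) while solid is left; crystals form when [coupling partner] > cs5 (cs5 = 47 mM, k5 = 0.12 h⁻¹)
    coupling partner + protic impurity → quenched reagent (k6 = 66 M⁻¹ h⁻¹, Ea6 = 51.0 kJ mol⁻¹)
    2 free catalyst → spent catalyst (k7 = 1100 M⁻¹ h⁻¹, Ea7 = 58.0 kJ mol⁻¹)
    (constants at 25 °C)

common to all: left-handed substrate 0.10 M; solid reagent 0.110 M; protic impurity 2.00 mM; free catalyst 0.33 mM; right-handed substrate 0.10 M; time 25 h
- Friday's: temperature 45 °C
- Monday's: temperature 25 °C

- the best flask by amount of left-handed product, in percent of the left-handed substrate and right-handed substrate together charged; "all alike" if 1.5 percentage points covers them all (Friday's / Monday's / all alike)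
- amount of left-handed product at the end, in percent of the left-handed substrate and right-handed substrate together charged, Friday's
- amount of left-handed product at the end, in percent of the left-handed substrate and right-handed substrate together charged, Monday's

- free catalyst is single-handed; left-handed substrate and right-handed substrate are mirror images of each other, charged as a racemate, each of them at the stated concentration
- a doubled species enters its step squared and goes two at a time
- as a solid, counted per litre of solution: solid reagent
- constants are those at 25 °C; use the activation energies and enthalpies for any other temperature
- at the start none of the solid reagent is in solution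

I split the question in two: how much coupling partner was turned, and what share of it went to the left-handed product. Both coupling steps are first order in c(coupling partner), so that is the concentration I reckoned first. For Monday's flask, taking the whole catalyst charge as working and binding as at equilibrium, I reckoned a pseudo-first-order constant of 0.157 h⁻¹ for the catalyst's use of it, faster than the 0.12 h⁻¹ of dissolving. The two are close, so I held c(coupling partner) at 23.5 mM, half of the solubility. Dissolving at that level for 25 h, less what stood in solution and the 2.00 mM of protic impurity, gave 45.0 mM turned, and I assumed the same figure for Friday's flask.

In this reckoning, the share is where the flasks part. In Monday's flask, intermediate A falls back at 1000 h⁻¹, faster than the 28.2 h⁻¹ at which it couples, so I treated binding as an equilibrium there and assumed the same for Friday's flask. At equal substrates, the product rates then stand in the selectivity factor s, the binding constant times the coupling constant of the left-handed path over the same product for the right-handed path: 17.1 on Monday's. The four temperature terms add to −119 kJ mol⁻¹, which brought s down to 0.836 on Friday's. With the left-handed share s/(1+s), and assuming the two substrates stayed equal, I committed to 10.2% for Friday's and 21.3% for Monday's, which put Monday's ahead.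

The forecast named Monday's, with 9.4% (8% to 11%) for Friday's and 23.7% (21% to 26.5%) for Monday's, holding that on warming “the selectivity for the left-handed product is lost”. The simulation gave 8.80% for Friday's and 22.7% for Monday's, so Monday's led.

In Monday's flask at 25.0 h, intermediate A had a half-life of 1.2 min by coupling, longer than the 2.50 s reckoned for falling back. Friday's products ended at a ratio of 0.854, against s of 0.836. For Monday's recipe at 50 °C, s comes to 0.417, which, with the same amount assumed turned, gives 6.62% of left-handed product. The run gave 6.51%, beside 14.1% of right-handed product, a ratio of 0.462.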